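The hydroazulene is cut at two bonds, C1–CH3 and C4–C5 (C1 is the methyl-bearing fusion carbon, C4 the carbinol, C5 the fusion CH, C6 the ester carbon). C1 lies β to C6 through C5, and C4 hangs on a three-carbon arm from C1, so one C5 enolate of a C6 ketone serves both bonds. In a single operation a chiral copper catalyst transfers methyl from Me3Al to C1 of an achiral 3-substituted cyclohepta-2,5-dienone, and the C5 aluminium enolate closes the five-membered ring on a pendant isopropyl ketone; dehydration gives the bicyclic enone. The precursor carries the 4-methyl-3-oxopentyl chain at C1 and the skipped C8=C9 alkene. C4, C5 and C6 are then relayed from C1.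

Key step: step 8

Remark on numbering: the text uses daucane numbering (C1 quaternary fusion carbon, C2 and C3 ring CH2, C4 carbinol, C5 fusion CH, C6 ester carbon, C7, C8(Me)=C9, C10); compound names use azulene numbering (C1 = 8a, C4 = 3, C5 = 3a, C6 = 4).

Remark on the chemistry: L is O,O'-(biphenyl-2,2'-diyl) N,N-bis[(R)-1-(naphthalen-2-yl)ethyl]phosphoramidite. Its sense of induction on this new dienone is assumed to follow that on simple 3-alkylcycloalkenones; the mirror-image ligand is used if the opposite face is served.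

Remark on the precursor: 10 is a β,γ-unsaturated ketone on its C7 side. Its side-chain ketone is therefore put in place before the dienone exists, and the ring expansion is run under buffered conditions without strong acid or base.

Step 1
Reactants: 1 2-hydroxy-4-methylbenzaldehyde; 2 3-methylbutan-2-one
Product: 3 (E)-1-(2-hydroxy-4-methylphenyl)-4-methylpent-1-en-3-one
Conditions: 2 (3 equiv), NaOH (3 equiv), EtOH–H2O, 0 °C → rt; aq. HCl to pH 5
Reagents that add atoms: none
Why: Claisen–Schmidt condensation: only the methyl side of the ketone can lose water after aldol addition, and the conjugated E alkene is the thermodynamic outcome.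

Step 2
Reactants: 3 (E)-1-(2-hydroxy-4-methylphenyl)-4-methylpent-1-en-3-one
Product: 4 (E)-1-[2-(tert-butyldimethylsilyloxy)-4-methylphenyl]-4-methylpent-1-en-3-one
Conditions: TBSCl (1.2 equiv), imidazole (2.5 equiv), DMF, rt
Reagents that add atoms: tert-butyldimethylsilyl chloride, CC(C)(C)[Si](C)(C)Cl
Why: Routine silylation of a phenol; the hindered silyl ether is chosen because it should survive dissolving-metal reduction and then become a regiodefined silyl enol ether.

Step 3
Reactants: 4 (E)-1-[2-(tert-butyldimethylsilyloxy)-4-methylphenyl]-4-methylpent-1-en-3-one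
Product: 5 1-[2-(tert-butyldimethylsilyloxy)-4-methylphenyl]-4-methylpentan-3-one
Conditions: H2 (1 atm), 5% Pd/C, EtOAc, rt
Reagents that add atoms: none
Why: Heterogeneous hydrogenation saturates the conjugated alkene and leaves the ketone, the arene and the aryl silyl ether alone.

Step 4
Reactants: 5 1-[2-(tert-butyldimethylsilyloxy)-4-methylphenyl]-4-methylpentan-3-one
Product: 6 1-[2-(tert-butyldimethylsilyloxy)-4-methylcyclohexa-1,4-dien-1-yl]-4-methylpentan-3-ol
Conditions: Li (10 equiv), NH3(l)–THF, t-BuOH (10 equiv), −78 → −33 °C; solid NH4Cl; cold neutral work-up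
Reagents that add atoms: none
Why: Birch reduction of an aryl silyl ether: protonation occurs at the two unsubstituted positions ortho and meta to oxygen, so oxygen and both alkyl groups stay on sp2 carbons and the tetrasubstituted silyl enol ether forms with fixed regiochemistry, while the side-chain ketone is reduced to the racemic carbinol (any ketone that escapes reduction converges at 8).

Step 5
Reactants: 6 1-[2-(tert-butyldimethylsilyloxy)-4-methylcyclohexa-1,4-dien-1-yl]-4-methylpentan-3-ol
Product: 7 1-[6-(tert-butyldimethylsilyloxy)-4-methylbicyclo[4.1.0]hept-3-en-1-yl]-4-methylpentan-3-ol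
Conditions: Et2Zn (3 equiv), CH2I2 (3 equiv), CH2Cl2, 0 °C; pyridine then aq. NH4Cl
Reagents that add atoms: diiodomethane, ICI
Why: Furukawa-type Simmons–Smith cyclopropanation: the electrophilic zinc carbenoid prefers the electron-rich silyl enol ether to the trialkyl alkene, the ring fusion is necessarily cis, and the racemic centres are cleared in step 7.

Step 6
Reactants: 7 1-[6-(tert-butyldimethylsilyloxy)-4-methylbicyclo[4.1.0]hept-3-en-1-yl]-4-methylpentan-3-ol
Product: 8 1-[6-(tert-butyldimethylsilyloxy)-4-methylbicyclo[4.1.0]hept-3-en-1-yl]-4-methylpentan-3-one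
Conditions: Dess–Martin periodinane (1.3 equiv), NaHCO3, CH2Cl2, 0 °C → rt
Reagents that add atoms: none
Why: Dess–Martin oxidation of the secondary alcohol under buffered conditions, placed here so that the isopropyl ketone is present before the acid- and base-labile skipped dienone exists.

Step 7
Reactants: 8 1-[6-(tert-butyldimethylsilyloxy)-4-methylbicyclo[4.1.0]hept-3-en-1-yl]-4-methylpentan-3-one
Product: 10 6-methyl-3-(4-methyl-3-oxopentyl)cyclohepta-2,5-dien-1-one, via β-chloro ketone 9 (not isolated)
Conditions: FeCl3 (2.5 equiv), pyridine (1 equiv), DMF, 0 °C → rt; then NaOAc (4 equiv), MeOH, rt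
Reagents that add atoms: none
Why: Ito–Saegusa ring expansion: one-electron oxidation of the siloxycyclopropane by trivalent iron cleaves the ring-fusion bond to the tertiary β-keto radical, chlorine transfer gives the β-chloro ketone, and acetate removes HCl by E1cB so that the new enone lies between the inserted CH and the chain-bearing carbon while C8=C9 should stay skipped.

Step 8
Reactants: 10 6-methyl-3-(4-methyl-3-oxopentyl)cyclohepta-2,5-dien-1-one
Product: 13 (8aR)-3-isopropyl-6,8a-dimethyl-2,5,8,8a-tetrahydroazulen-4(1H)-one, via dimethylaluminium enolate 11 (not isolated), via bicyclic ketol 12 (not isolated)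
Conditions: copper thiophene-2-carboxylate (monovalent copper, 5 mol %), L (10 mol %), Me3Al (2.5 equiv), Et2O, −30 → 0 °C; aq. potassium sodium tartrate; crude 12: MsCl (1.5 equiv), Et3N (4 equiv), DMAP (0.1 equiv), CH2Cl2, 0 °C
Reagents that add atoms: trimethylaluminium, C[Al](C)C
Why: Transmetallation from Me3Al gives a chiral copper–methyl species that adds to C1, the β-carbon of the only conjugated enone in 10, and leaves the C5 dimethylaluminium enolate 11 with fixed regiochemistry; on warming, 11 attacks the aluminium-bound isopropyl ketone at C4, and the tertiary ketol 12 is dehydrated through its mesylate by E1cB towards C5, the only direction that gives a conjugated alkene. The closest known chemistry is the copper-catalysed asymmetric conjugate addition of trialkylaluminium reagents to 3-substituted cycloalkenones with use of the aluminium enolate, together with conjugate addition–aldol cyclisations of keto-enones. The five-membered ring closes in a 5-(enolexo)-exo-trig aldol. The C1 quaternary centre is the only stereocentre kept and is set by the ligand, which distinguishes the ring-CH2 (C10) side of trigonal C1 from the chain-CH2 (C2) side; the two ketol centres are erased on dehydration. The step needs 1,4-addition to outrun 1,2-addition to either carbonyl, which the low temperature, the ether solvent and the branching next to the side-chain carbonyl favour, and it needs the skipped C8=C9 alkene to stay in place, for which the cold, non-acidic dehydration is chosen.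

Step 9
Reactants: 13 (8aR)-3-isopropyl-6,8a-dimethyl-2,5,8,8a-tetrahydroazulen-4(1H)-one
Product: 14 (4R,8aR)-3-isopropyl-6,8a-dimethyl-1,2,4,5,8,8a-hexahydroazulen-4-ol
Conditions: (S)-1-methyl-3,3-diphenyltetrahydro-1H,3H-pyrrolo[1,2-c][1,3,2]oxazaborole (0.5 equiv), catecholborane (2 equiv), toluene, −78 °C; MeOH, aq. NaOH wash
Reagents that add atoms: none
Why: Corey–Bakshi–Shibata reduction under reagent control: the oxazaborolidine should bind the carbonyl with the fully substituted alkenyl carbon (C5) as the large group and the C7 methylene as the small one, so that hydride enters C6 from the face opposite the C1 methyl and the new hydroxyl is cis to that methyl, while catecholborane at −78 °C attacks only the carbonyl.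

Step 10
Reactants: 14 (4R,8aR)-3-isopropyl-6,8a-dimethyl-1,2,4,5,8,8a-hexahydroazulen-4-ol
Product: 15 (3R,3aS,4R,8aR)-3,3a-epoxy-3-isopropyl-6,8a-dimethyl-1,2,3,3a,4,5,8,8a-octahydroazulen-4-ol
Conditions: VO(acac)2 (5 mol %), t-BuOOH (1.5 equiv, in decane), CH2Cl2, 0 °C → rt
Reagents that add atoms: tert-butyl hydroperoxide, CC(C)(C)OO
Why: Hydroxyl-directed vanadium-catalysed epoxidation: the vanadate ester of the allylic C6 alcohol delivers oxygen to the C4=C5 face on its own side, which is the face of the C1 methyl, and the allylic tetrasubstituted alkene reacts much faster than the homoallylic C8=C9.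

Step 11
Reactants: 15 (3R,3aS,4R,8aR)-3,3a-epoxy-3-isopropyl-6,8a-dimethyl-1,2,3,3a,4,5,8,8a-octahydroazulen-4-ol
Product: 18 (3R,3aR,8aR)-3-hydroxy-3-isopropyl-6,8a-dimethyl-2,3,3a,5,8,8a-hexahydroazulen-4(1H)-one, via epoxy silyl ether 16 (not isolated), via β-silyloxy ketone 17 (not isolated)
Conditions: TMSOTf (2.2 equiv), iPr2NEt (2.5 equiv), CH2Cl2, −78 → −40 °C; then citric acid, MeOH, 0 °C
Reagents that add atoms: none
Why: Silyl-triflate-promoted semipinacol (non-aldol aldol) rearrangement of a 2,3-epoxy silyl ether: the C6 hydrogen, antiperiplanar to the C5–O bond because hydroxyl and epoxide are cis, shifts to C5 with inversion as that bond breaks and C6 becomes the ketone, so that C5–H ends up trans to the retained C4–O bond and to the C1 methyl (trans ring fusion), and dilute acid then frees the tertiary alcohol.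

Step 12
Reactants: 18 (3R,3aR,8aR)-3-hydroxy-3-isopropyl-6,8a-dimethyl-2,3,3a,5,8,8a-hexahydroazulen-4(1H)-one
Product: 19 (3R,3aS,4S,8aR)-3-isopropyl-6,8a-dimethyl-1,2,3,3a,4,5,8,8a-octahydroazulene-3,4-diol
Conditions: Me4NBH(OAc)3 (5 equiv), MeCN–AcOH (1:1), −30 → 0 °C; aq. potassium sodium tartrate
Reagents that add atoms: none
Why: Evans–Saksena reduction: the C4 hydroxyl exchanges onto boron and hydride is delivered within the molecule to the C6 carbonyl from the face of the C4–O bond, which should give the 1,3-anti diol with the C6 hydroxyl on the face of C5–H and opposite to the C1 methyl.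

Step 13
Reactants: 19 (3R,3aS,4S,8aR)-3-isopropyl-6,8a-dimethyl-1,2,3,3a,4,5,8,8a-octahydroazulene-3,4-diol; 20 2-acetoxybenzoyl chloride
Product: 22 (3R,3aS,4S,8aR)-3-hydroxy-3-isopropyl-6,8a-dimethyl-1,2,3,3a,4,5,8,8a-octahydroazulen-4-yl 2-hydroxybenzoate, via O-acetylsalicylate 21 (not isolated)
Conditions: 20 (1.5 equiv), pyridine (3 equiv), DMAP (0.2 equiv), CH2Cl2, 0 °C → rt; then pyrrolidine (4 equiv), rt
Reagents that add atoms: none
Why: DMAP-catalysed acylation takes place only at the secondary C6 hydroxyl (the tertiary C4 hydroxyl is inert) with retention at C6, and the aryl acetate is then removed by aminolysis with pyrrolidine because a phenyl ester is far more electrophilic than the hindered, hydrogen-bonded salicylate.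

Compound list

1 | 2-hydroxy-4-methylbenzaldehyde | Cc1ccc(C=O)c(O)c1 | starting material
2 | 3-methylbutan-2-one | CC(C)C(C)=O | starting material
3 | (E)-1-(2-hydroxy-4-methylphenyl)-4-methylpent-1-en-3-one | CC(C)C(=O)/C=C/c1ccc(C)cc1O | intermediate
4 | (E)-1-[2-(tert-butyldimethylsilyloxy)-4-methylphenyl]-4-methylpent-1-en-3-one | CC(C)C(=O)/C=C/c1ccc(C)cc1O[Si](C)(C)C(C)(C)C | intermediate
5 | 1-[2-(tert-butyldimethylsilyloxy)-4-methylphenyl]-4-methylpentan-3-one | CC(C)C(=O)CCc1ccc(C)cc1O[Si](C)(C)C(C)(C)C | intermediate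
6 | 1-[2-(tert-butyldimethylsilyloxy)-4-methylcyclohexa-1,4-dien-1-yl]-4-methylpentan-3-ol, racemic | CC(C)C(O)CCC1=C(O[Si](C)(C)C(C)(C)C)CC(C)=CC1 | intermediate
7 | 1-[6-(tert-butyldimethylsilyloxy)-4-methylbicyclo[4.1.0]hept-3-en-1-yl]-4-methylpentan-3-ol, racemic, cis-fused cyclopropane, both carbinol epimers | CC(C)C(O)CCC12CC=C(C)CC1(O[Si](C)(C)C(C)(C)C)C2 | intermediate
8 | 1-[6-(tert-butyldimethylsilyloxy)-4-methylbicyclo[4.1.0]hept-3-en-1-yl]-4-methylpentan-3-one, racemic | CC(C)C(=O)CCC12CC=C(C)CC1(O[Si](C)(C)C(C)(C)C)C2 | intermediate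
9 | 3-chloro-6-methyl-3-(4-methyl-3-oxopentyl)cyclohept-5-en-1-one, racemic | CC(C)C(=O)CCC1(Cl)CC=C(C)CC(=O)C1 | intermediate
10 | 6-methyl-3-(4-methyl-3-oxopentyl)cyclohepta-2,5-dien-1-one | CC1=CCC(CCC(=O)C(C)C)=CC(=O)C1 | intermediate
11 | dimethylaluminium (R)-3,6-dimethyl-3-(4-methyl-3-oxopentyl)cyclohepta-1,5-dien-1-olate | CC1=CC[C@@](C)(CCC(=O)C(C)C)C=C(O[Al](C)C)C1 | intermediate
12 | (8aR)-3-hydroxy-3-isopropyl-6,8a-dimethyl-2,3,3a,5,8,8a-hexahydroazulen-4(1H)-one, C3 and C3a not assigned (cis fusion expected) | CC1=CC[C@@]2(C)CCC(O)(C(C)C)C2C(=O)C1 | intermediate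
13 | (8aR)-3-isopropyl-6,8a-dimethyl-2,5,8,8a-tetrahydroazulen-4(1H)-one | CC1=CC[C@@]2(C)CCC(C(C)C)=C2C(=O)C1 | intermediate
14 | (4R,8aR)-3-isopropyl-6,8a-dimethyl-1,2,4,5,8,8a-hexahydroazulen-4-ol, hydroxyl cis to the 8a-methyl | CC1=CC[C@@]2(C)CCC(C(C)C)=C2[C@H](O)C1 | intermediate
15 | (3R,3aS,4R,8aR)-3,3a-epoxy-3-isopropyl-6,8a-dimethyl-1,2,3,3a,4,5,8,8a-octahydroazulen-4-ol, epoxide oxygen, hydroxyl and 8a-methyl on one face | CC1=CC[C@@]2(C)CC[C@]3(C(C)C)O[C@]23[C@H](O)C1 | intermediate
16 | [(3R,3aS,4R,8aR)-3,3a-epoxy-3-isopropyl-6,8a-dimethyl-1,2,3,3a,4,5,8,8a-octahydroazulen-4-yl]oxytrimethylsilane | CC1=CC[C@@]2(C)CC[C@]3(C(C)C)O[C@]23[C@H](O[Si](C)(C)C)C1 | intermediate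
17 | (3R,3aR,8aR)-3-isopropyl-6,8a-dimethyl-3-(trimethylsilyloxy)-2,3,3a,5,8,8a-hexahydroazulen-4(1H)-one | CC1=CC[C@@]2(C)CC[C@@](O[Si](C)(C)C)(C(C)C)[C@@H]2C(=O)C1 | intermediate
18 | (3R,3aR,8aR)-3-hydroxy-3-isopropyl-6,8a-dimethyl-2,3,3a,5,8,8a-hexahydroazulen-4(1H)-one, trans-fused | CC1=CC[C@@]2(C)CC[C@@](O)(C(C)C)[C@@H]2C(=O)C1 | intermediate
19 | (3R,3aS,4S,8aR)-3-isopropyl-6,8a-dimethyl-1,2,3,3a,4,5,8,8a-octahydroazulene-3,4-diol | CC1=CC[C@@]2(C)CC[C@@](O)(C(C)C)[C@@H]2[C@@H](O)C1 | intermediate
20 | 2-acetoxybenzoyl chloride | CC(=O)Oc1ccccc1C(Cl)=O | starting material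
21 | (3R,3aS,4S,8aR)-3-hydroxy-3-isopropyl-6,8a-dimethyl-1,2,3,3a,4,5,8,8a-octahydroazulen-4-yl 2-acetoxybenzoate | CC1=CC[C@@]2(C)CC[C@@](O)(C(C)C)[C@@H]2[C@@H](OC(=O)c2ccccc2OC(C)=O)C1 | intermediate
22 | (3R,3aS,4S,8aR)-3-hydroxy-3-isopropyl-6,8a-dimethyl-1,2,3,3a,4,5,8,8a-octahydroazulen-4-yl 2-hydroxybenzoate | CC1=CC[C@@]2(C)CC[C@@](O)(C(C)C)[C@@H]2[C@@H](OC(=O)c2ccccc2O)C1 | target

Total step count: 13. Longest linear sequence: 13 steps (1 to 22); 2 and 20 enter in steps 1 and 13.

Steps most likely to fail, highest risk first: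

Step 8. The cascade may come apart: the aluminium enolate may add too slowly to the hindered ketone while excess Me3Al attacks that ketone, facial discrimination at C1 may be insufficient, or the skipped alkene may migrate during dehydration. The fallback sets out from 10 and comes back at 12. Only the conjugate addition is run, and the enolate is quenched at −30 °C with TMSOTf to isolate the silyl enol ether (R)-trimethyl{[3,6-dimethyl-3-(4-methyl-3-oxopentyl)cyclohepta-1,5-dien-1-yl]oxy}silane F1. The ring is then closed in a separate intramolecular Mukaiyama aldol (TiCl4, CH2Cl2, −78 °C) to ketol 12, which is dehydrated to 13 as in the main route.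

Step 11. The epoxide may ionise at C4 instead of C5, giving elimination or ring contraction in place of the hydride shift, or the product ketone may be silylated as a dienol ether and return with a shifted double bond. The fallback sets out from 15 and comes back at 18. Compound 15 is oxidised with Dess–Martin periodinane to the epoxy ketone (3R,3aR,8aR)-3,3a-epoxy-3-isopropyl-6,8a-dimethyl-2,3,3a,5,8,8a-hexahydroazulen-4(1H)-one F2, and its α C–O bond is cleaved with SmI2 (THF–MeOH, −78 °C). The carbonyl then dictates which C–O bond breaks, and protonation of the samarium enolate at C5 from the face opposite the C1 methyl and the C4 alkoxide should give 18.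

Step 7. The oxidative opening may stall at the hindered silyl ether, or acid released in the iron step may pull C8=C9 into conjugation. The fallback uses a carbene ring expansion, sets out from 5 and comes back at 10:
- Compound 5 is ketalised (ethane-1,2-diol, TsOH, benzene, water removal) to tert-butyl{2-[2-(2-isopropyl-1,3-dioxolan-2-yl)ethyl]-5-methylphenoxy}dimethylsilane F3.
- Birch reduction gives tert-butyl({2-[2-(2-isopropyl-1,3-dioxolan-2-yl)ethyl]-5-methylcyclohexa-1,4-dien-1-yl}oxy)dimethylsilane F4.
- Dibromocarbene (CHBr3, KOtBu, pentane, −20 °C) adds to the enol ether to give {7,7-dibromo-6-[2-(2-isopropyl-1,3-dioxolan-2-yl)ethyl]-3-methylbicyclo[4.1.0]hept-3-en-1-yl}oxy(tert-butyl)dimethylsilane F5.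
- Buffered AgNO3 in aqueous acetone opens F5 to 2-bromo-3-[2-(2-isopropyl-1,3-dioxolan-2-yl)ethyl]-6-methylcyclohepta-2,5-dien-1-one F6.
- Zn in aqueous AcOH removes the vinylic bromine and hydrolyses the ketal to give 10. This must be done promptly, because heat or base would eliminate HBr from F6 towards a tropone.

Further compounds

F1 | step 8 | (R)-trimethyl{[3,6-dimethyl-3-(4-methyl-3-oxopentyl)cyclohepta-1,5-dien-1-yl]oxy}silane | CC1=CC[C@@](C)(CCC(=O)C(C)C)C=C(O[Si](C)(C)C)C1
F2 | step 11 | (3R,3aR,8aR)-3,3a-epoxy-3-isopropyl-6,8a-dimethyl-2,3,3a,5,8,8a-hexahydroazulen-4(1H)-one | CC1=CC[C@@]2(C)CC[C@]3(C(C)C)O[C@]23C(=O)C1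
F3 | step 7 | tert-butyl{2-[2-(2-isopropyl-1,3-dioxolan-2-yl)ethyl]-5-methylphenoxy}dimethylsilane | CC(C)C1(CCc2ccc(C)cc2O[Si](C)(C)C(C)(C)C)OCCO1
F4 | step 7 | tert-butyl({2-[2-(2-isopropyl-1,3-dioxolan-2-yl)ethyl]-5-methylcyclohexa-1,4-dien-1-yl}oxy)dimethylsilane | CC(C)C1(CCC2=C(O[Si](C)(C)C(C)(C)C)CC(C)=CC2)OCCO1
F5 | step 7 | {7,7-dibromo-6-[2-(2-isopropyl-1,3-dioxolan-2-yl)ethyl]-3-methylbicyclo[4.1.0]hept-3-en-1-yl}oxy(tert-butyl)dimethylsilane | CC(C)C1(CCC23CC=C(C)CC2(O[Si](C)(C)C(C)(C)C)C3(Br)Br)OCCO1
F6 | step 7 | 2-bromo-3-[2-(2-isopropyl-1,3-dioxolan-2-yl)ethyl]-6-methylcyclohepta-2,5-dien-1-one | CC(C)C1(CCC2=C(Br)C(=O)CC(C)=CC2)OCCO1
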